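Two sums stay fixed in this closed flask: c(free monomer) + c(monomer in chains) stands at the charge of free monomer, and c(initiator) + c(living end) + 2 c(dead end) stands at the charge of initiator, since each dead end took two living ends.

- west: free monomer 0.20 M; initiator 5 mol%; time 6.0 min
- south: free monomer 0.20 M; initiator 5 mol%; time 25 min

    free monomer + initiator → living end + monomer in chains (k1 = 0.161 M⁻¹ s⁻¹)
    free monomer + living end → monomer in chains + living end, rate k2*[living end]*[free monomer] (k2 = 0.192 M⁻¹ s⁻¹)
    2 living end → dead end (k3 = 0.743 M⁻¹ s⁻¹)
    monomer in chains + living end → free monomer + living end, rate k4*[living end] as long as [monomer in chains] is above zero (k4 = 0.0203 s⁻¹)

- which of the two ends with the longer chains by the average number of monomer units in a chain (chains begun, living or dead) ("neither" if they lie within 10%) (west / south / neither)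
- average number of monomer units in a chain (chains begun, living or dead) at the end, west
- average number of monomer units in a chain (chains begun, living or dead) at the end, south

What is the length, then? It is c(monomer in chains) over the initiator used, because each initiator used begins one chain, living or dead.

How soon is the initiator used? Its lifetime against the charged free monomer is 31.1 s, far shorter than west's time. So I start all 0.0100 M of chains at once, each holding one unit.

And the living ends? Under pairing, c(living end) = 0.0100 M/(1 + t/τ), with τ = 67.3 s.

What can be frozen? Free monomer, which makes net growth pseudo-first-order in living end. Integrating gives a gain of W ln(1 + t/τ), where W is the growth constant times c(free monomer), less the unzipping constant, all over twice the pairing constant: the gain per e-fold of time.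

But frozen at which value? At the charge, W is 0.0122 M, and west reaches 0.0325 M in chains. That is too much, since free monomer has fallen meanwhile. Freezing instead at the charge less half of that, 0.184 M, gives W = 0.0101 M, and west's length is 2.86.

For south, the same correction, half of the chains reckoned at the charge, freezes free monomer at 0.176 M, and W becomes 0.00906 M. South's length is 3.85, so I say south, longer by more than the margin.

The forecast also says south, with 2.8 for west, below mine, and 3.9 for south, above mine, on the ground that “the chains keep growing slowly”.

The flask gives south, with 2.89 in west and 3.98 in south. Between the two ends monomer in chains rose by 0.0109 M, and W gives 0.0131 M. The neighbour flask is west with 0.050 M of free monomer at the same loading. Its charge stands below the equilibrium monomer concentration, the unzipping constant over the growth constant, 0.106 M. So W turns from 0.0101 M to −0.00720 M, and the reckoning gives −0.00361 M in chains, below zero. That neighbour holds 0.0422% of its charge in chains at 6.00 min, or 0.00894 units per chain.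

The numbers of this flask stand for no real mixture; the result is computed.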